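**Retrosynthetic overview**

1. Locants follow the daucane skeleton: C1 quaternary ring-fusion C–CH3, C2 CHOH, C3 CH2, C4 C(OH)iPr, C5 ring-fusion CH, C6 and C10 the acyloxy carbons next to C5 and C1, C7 CH2, C8/C9 epoxide; α is the face of H-5 and the C1 methyl. Endgame: DDQ release of 2-OH ⇐ double angeloylation ⇐ hydroxyl-directed α-epoxidation of C8=C9.
2. Seven-membered ring: ring-closing metathesis at C8=C9 of a triol diene, which comes from a temporary γ-lactone (C6 carbonyl tied to O10) by reduction to the lactol and chelation-controlled methallyl addition at C6.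
3. Key disconnection: the cyclopentane C1–C5 is a double-aldol retron (carbinols C2 and C4 in a 1,3-relation, C5 α to the oxygenated C6, non-enolisable quaternary C1 between C2 and C5). Bonds C2–C3 and C4–C5 are therefore made in one formal [3+2] between the enol silane of 3-methylbutan-2-one (C3, C4, isopropyl) and the 1,3-dipole C2–C1–C5.
4. That dipole is stored as a donor–acceptor cyclopropane (extra bond C2–C5, donor oxygen on C2, acceptor lactone carbonyl C6) fused to the lactone. Both temporary rings come from one chiral-dirhodium-catalysed intramolecular cyclopropanation of an (S)-configured diazoacetate, whose carbinol centre (C10) is secured beforehand by a lipase resolution and which then sets C1 and C5.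
5. Order of ring formation: cyclopropane + γ-lactone (step 5) → cyclopentane with cleavage of the cyclopropane (step 7) → lactone opened (steps 8–9) → cycloheptene (step 10) → oxirane (step 11).

Key step: step 7

Assumption: the SMILES is taken literally as a cis-fused daucane (H-5 and the C1 methyl on the same face), and compounds 1, 2, 4, 7, 10, 16, 20 and the catalysts are regarded as commercial.

**Route**

Step 1
Reactants: 1 (E)-3-ethoxy-2-methylprop-2-enal (3-ethoxymethacrolein); 2 naphthalen-2-ylmethanol
Product: 3 (E)-2-methyl-3-(naphthalen-2-ylmethoxy)prop-2-enal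
Conditions: PPTS (5 mol %), toluene, 80 °C, EtOH removed under reduced pressure
Reagents that add atoms: none
Why: Acid-catalysed addition–elimination at the β-carbon of the vinylogous formate (transetherification) exchanges ethoxy for the oxidatively removable 2-naphthylmethoxy group, driven by removal of ethanol, and keeps the thermodynamically preferred E enol ether.

Step 2
Reactants: 3; 4 vinylmagnesium bromide
Product: 5 rac-(1E)-2-methyl-1-(naphthalen-2-ylmethoxy)penta-1,4-dien-3-ol
Conditions: CH2=CHMgBr, THF, −78 °C; sat. aq NaHCO3, base-washed glassware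
Reagents that add atoms: none
Why: Grignard 1,2-addition to the aldehyde of a β-alkoxy enal (the β-carbon is deactivated by the alkoxy donor) gives the acid-labile bis-allylic carbinol as a racemate, whose carbinol centre (later C10) is resolved in step 3.

Step 3
Reactants: 5
Product: 6 (1E,3S)-2-methyl-1-(naphthalen-2-ylmethoxy)penta-1,4-dien-3-ol
Conditions: immobilised Candida antarctica lipase B, vinyl acetate (3 equiv), Et3N (1 mol %), MTBE, rt, run until the (R)-alcohol is consumed; chromatography on Et3N-deactivated silica
Reagents that add atoms: none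
Why: Lipase-catalysed kinetic resolution by enantioselective transesterification should, following Kazlauskas' rule (vinyl as the medium and the α-methylalkenyl group as the large substituent), acetylate the (R)-alcohol and leave the (S)-alcohol, which is separated from the acetate and carries the future C10 configuration, while the neutral conditions spare the acid-labile enol ether.

Step 4
Reactants: 6; 7 glyoxylic acid chloride p-toluenesulfonylhydrazone
Product: 8 (1E,3S)-2-methyl-1-(naphthalen-2-ylmethoxy)penta-1,4-dien-3-yl diazoacetate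
Conditions: 7, PhNMe2, CH2Cl2, 0 °C; then Et3N, 0 °C; filtration through basic alumina
Reagents that add atoms: none
Why: O-acylation by the acid chloride followed by base-induced loss of p-toluenesulfinate from the tosylhydrazone (Bamford–Stevens-type diazo formation) gives the diazoacetate under basic conditions that the enol ether tolerates and that do not touch the carbinol centre.

Step 5
Reactants: 8
Product: 9 (1S,4S,5R,6R)-4-ethenyl-5-methyl-6-(naphthalen-2-ylmethoxy)-3-oxabicyclo[3.1.0]hexan-2-one (vinyl cis to the cyclopropane, naphthylmethoxy exo)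
Conditions: Rh2(MPPIM)4 {dirhodium tetrakis[methyl 2-oxo-1-(3-phenylpropanoyl)imidazolidine-4-carboxylate]} (1 mol %), CH2Cl2, 40 °C, slow addition of 8
Reagents that add atoms: none
Why: Intramolecular cyclopropanation of a secondary allylic diazoacetate by the electrophilic chiral dirhodium carboxamidate carbenoid should add to the electron-rich enol ether in preference to the vinyl group; the S carbinol centre places its vinyl group on the endo side of the forming lactone (the exo position would eclipse the bridgehead methyl), which fixes C1 and C5 relative to C10, the catalyst enantiomer is chosen as the matched one to reinforce this preference, and the exo position of the naphthylmethoxy group follows from stereospecific syn addition to the E enol ether.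

Step 6
Reactants: 10 3-methylbutan-2-one
Product: 11 3-methyl-2-(trimethylsilyloxy)but-1-ene
Conditions: LiN(iPr)2, THF, −78 °C; Me3SiCl, −78 °C → rt
Reagents that add atoms: chlorotrimethylsilane, C[Si](C)(C)Cl
Why: Kinetic deprotonation at the methyl group of the methyl ketone and O-silylation give the terminal enol silane that serves as the two-carbon partner C3–C4.

Step 7
Reactants: 9; 11
Product: 14 (3S,3aR,4S,6S,6aS)-3-ethenyl-6-hydroxy-3a-methyl-4-(naphthalen-2-ylmethoxy)-6-(propan-2-yl)hexahydro-1H-cyclopenta[c]furan-1-one, via trichlorotin enolate 12 (not isolated), via trimethylsilyl ether 13 (not isolated)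
Conditions: 11 (2 equiv), SnCl4 (0.3 equiv), CH2Cl2, −78 → −40 °C; then 1 M HCl, THF, 0 °C
Reagents that add atoms: none
Why: SnCl4 activates the lactone carbonyl and the 2-naphthylmethoxy donor opens the strained C2–C5 bond to a 1,3-zwitterion (C2 oxocarbenium ion, C5/C6 tin enolate); the CH2 terminus of 11 adds to C2 (Mukaiyama aldol-type addition, bond C2–C3) to give 12, whose freed isopropyl ketone carbon C4 is attacked by the tethered enolate carbon C5 (intramolecular aldol addition, bond C4–C5), silyl transfer giving 13 and acidic work-up 14. The closest known reaction type is the Lewis-acid-promoted formal [3+2] cycloaddition of 2-alkoxycyclopropyl esters and ketones with silyl enol ethers. The cyclopentane closes in a 5-(enolexo)-exo-trig mode and can only be cis-fused to the five-membered lactone, which fixes C5 (H-5 cis to the C1 methyl). C4 is controlled by the tin chelate between enolate oxygen and ketone oxygen in a closed transition state, which puts O4 cis to the lactone carbonyl and the isopropyl group on the convex face; C2 is controlled by the quaternary centre C1 through Felkin–Anh addition to the oxocarbenium ion anti to its bulkiest substituent (C10 with the vinyl group), which puts O2 cis to C10 and cis to O4. The step needs regioselective ring opening and regiospecific enolate formation, secured because only the C2–C5 bond joins donor and acceptor carbons and the enolate is born at C5, the only α-carbon of the lactone; it also needs C-attack of 11 at C2 rather than re-closure, secured by the reversibility of three-membered ring closure and the excess of 11.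

Step 8
Reactants: 14
Product: 15 (3S,3aR,4S,6S,6aS)-3-ethenyl-3a-methyl-4-(naphthalen-2-ylmethoxy)-6-(propan-2-yl)hexahydro-1H-cyclopenta[c]furan-1,6-diol (lactol, both anomers)
Conditions: iBu2AlH (2.2 equiv), CH2Cl2, −78 °C; aq potassium sodium tartrate
Reagents that add atoms: none
Why: Partial reduction of the γ-lactone at low temperature stops at the tetrahedral aluminium hemiacetal and releases the lactol on work-up, the first equivalent of hydride being consumed by the tertiary hydroxyl.

Step 9
Reactants: 15; 16 2-methylallylmagnesium chloride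
Product: 17 (1S,2S,4S,5R,6R,10S)-configured seco-triol: cyclopentane C1–C5 with 1-CH3, 2-(naphthalen-2-ylmethoxy), 4-OH and 4-isopropyl, carrying at C1 the (S)-1-hydroxyprop-2-en-1-yl group (C10, C9) and at C5 the (R)-1-hydroxy-3-methylbut-3-en-1-yl group (C6, C7, C8)
Conditions: CH2=C(CH3)CH2MgCl (4 equiv), Et2O/CH2Cl2, −78 → −20 °C; aq NH4Cl
Reagents that add atoms: none
Why: The lactol opens under the basic conditions to the C6 aldehyde, and the allylic Grignard reagent should add under 1,3-chelation control (magnesium bridging the aldehyde oxygen and the cis-disposed C4 alkoxide, Cram-chelate model) from the face anti to ring carbon C1 of the fused chelate, which gives the 6R (6α-O) carbinol.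

Step 10
Reactants: 17
Product: 18 (1S,2S,4S,5R,6R,10S)-2-(naphthalen-2-ylmethoxy)dauc-8-ene-4,6,10-triol (cis-fused; 2β-O, 4β-OH, 6α-OH, 10α-OH)
Conditions: second-generation Grubbs catalyst [RuCl2(=CHPh)(H2IMes)(PCy3)] (5 mol %), CH2Cl2 (0.005 M), 40 °C
Reagents that add atoms: none
Why: Ring-closing olefin metathesis between the monosubstituted and the 1,1-disubstituted alkene closes the seven-membered ring as the trisubstituted C8=C9 olefin, helped by the cis disposition of the two side chains on the cyclopentane, and creates no stereocentre.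

Step 11
Reactants: 18
Product: 19 (1S,2S,4S,5R,6R,8S,9R,10R)-8,9-epoxy-2-(naphthalen-2-ylmethoxy)daucane-4,6,10-triol (8α,9α-epoxide)
Conditions: VO(acac)2 (5 mol %), tBuOOH, CH2Cl2, 0 °C → rt
Reagents that add atoms: tert-butyl hydroperoxide, CC(C)(C)OO
Why: In this vanadium-catalysed hydroxyl-directed epoxidation the allylic 10α-OH and the homoallylic 6α-OH both bind the metal peroxide and deliver oxygen to the α-face of C8=C9, setting C8 and C9.

Step 12
Reactants: 19; 20 angelic acid [(2Z)-2-methylbut-2-enoic acid]
Product: 21 (1R,2S,4S,5R,6R,8S,9R,10R)-8,9-epoxy-4-hydroxy-2-(naphthalen-2-ylmethoxy)daucane-6,10-diyl bis[(2Z)-2-methylbut-2-enoate]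
Conditions: 20 (6 equiv), 2,4,6-trichlorobenzoyl chloride, Et3N, toluene, rt (mixed anhydride pre-formed); then 19, 75 °C
Reagents that add atoms: none
Why: Yamaguchi-type esterification through the pre-formed mixed anhydride acylates the two secondary hydroxyls without a nucleophilic catalyst, so the Z geometry of the angelate should survive, while the tertiary 4-OH is too hindered to react and O2 is masked.

Step 13
Reactants: 21
Product: 22 (1R,2S,4S,5R,6R,8S,9R,10R)-8,9-epoxy-2,4-dihydroxydaucane-6,10-diyl bis[(2Z)-2-methylbut-2-enoate] (target; 2β,4β-diol, 6α,10α-diester, 8α,9α-epoxide, cis ring fusion)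
Conditions: DDQ (2 equiv), CH2Cl2/pH 7 phosphate buffer (10:1), 0 °C → rt
Reagents that add atoms: none
Why: Oxidative cleavage of the 2-naphthylmethyl ether (benzylic hydride abstraction by DDQ, then hydrolysis of the oxocarbenium ion by water, which also prevents capture by the cis 4-OH) releases the 2β-OH and should leave the electron-poor angelate alkenes, the epoxide and the tertiary alcohol untouched.

**Compound list**

1 | (E)-3-ethoxy-2-methylprop-2-enal | O=C/C(C)=C/OCC | starting material
2 | naphthalen-2-ylmethanol | OCc1ccc2ccccc2c1 | starting material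
3 | (E)-2-methyl-3-(naphthalen-2-ylmethoxy)prop-2-enal | O=C/C(C)=C/OCc1ccc2ccccc2c1 | intermediate
4 | vinylmagnesium bromide | C=C[Mg]Br | starting material
5 | rac-(1E)-2-methyl-1-(naphthalen-2-ylmethoxy)penta-1,4-dien-3-ol (racemic at C3) | C=CC(O)/C(C)=C/OCc1ccc2ccccc2c1 | intermediate
6 | (1E,3S)-2-methyl-1-(naphthalen-2-ylmethoxy)penta-1,4-dien-3-ol | O[C@@H](C=C)/C(C)=C/OCc1ccc2ccccc2c1 | intermediate
7 | glyoxylic acid chloride p-toluenesulfonylhydrazone | Cc1ccc(cc1)S(=O)(=O)NN=CC(Cl)=O | starting material
8 | (1E,3S)-2-methyl-1-(naphthalen-2-ylmethoxy)penta-1,4-dien-3-yl diazoacetate | [N-]=[N+]=CC(=O)O[C@@H](C=C)/C(C)=C/OCc1ccc2ccccc2c1 | intermediate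
9 | (1S,4S,5R,6R)-4-ethenyl-5-methyl-6-(naphthalen-2-ylmethoxy)-3-oxabicyclo[3.1.0]hexan-2-one | O=C1O[C@@H](C=C)[C@@]2(C)[C@H](OCc3ccc4ccccc4c3)[C@@H]12 | intermediate
10 | 3-methylbutan-2-one | CC(=O)C(C)C | starting material
11 | 3-methyl-2-(trimethylsilyloxy)but-1-ene | C=C(O[Si](C)(C)C)C(C)C | intermediate
12 | trichlorotin enolate of the ring-opened adduct: 5-ethenyl-4-methyl-4-[4-methyl-1-(naphthalen-2-ylmethoxy)-3-oxopentyl]-2-(trichlorostannyloxy)-4,5-dihydrofuran, configurations at C1, C2 and C10 as in 14 | Cl[Sn](Cl)(Cl)OC1=C[C@](C)([C@@H](OCc2ccc3ccccc3c2)CC(=O)C(C)C)[C@H](C=C)O1 | intermediate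
13 | 6-O-trimethylsilyl ether of 14 | O=C1O[C@@H](C=C)[C@@]2(C)[C@@H](OCc3ccc4ccccc4c3)C[C@](O[Si](C)(C)C)(C(C)C)[C@@H]12 | intermediate
14 | (3S,3aR,4S,6S,6aS)-3-ethenyl-6-hydroxy-3a-methyl-4-(naphthalen-2-ylmethoxy)-6-(propan-2-yl)hexahydro-1H-cyclopenta[c]furan-1-one | O=C1O[C@@H](C=C)[C@@]2(C)[C@@H](OCc3ccc4ccccc4c3)C[C@](O)(C(C)C)[C@@H]12 | intermediate
15 | (3S,3aR,4S,6S,6aS)-3-ethenyl-3a-methyl-4-(naphthalen-2-ylmethoxy)-6-(propan-2-yl)hexahydro-1H-cyclopenta[c]furan-1,6-diol (lactol, anomeric mixture) | OC1O[C@@H](C=C)[C@@]2(C)[C@@H](OCc3ccc4ccccc4c3)C[C@](O)(C(C)C)[C@@H]12 | intermediate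
16 | 2-methylallylmagnesium chloride | CC(=C)C[Mg]Cl | starting material
17 | (1S,2S,4S,5R,6R,10S)-seco-triol diene (see step 9) | C=C(C)C[C@@H](O)[C@@H]1[C@@](O)(C(C)C)C[C@H](OCc2ccc3ccccc3c2)[C@]1(C)[C@@H](O)C=C | intermediate
18 | (1S,2S,4S,5R,6R,10S)-2-(naphthalen-2-ylmethoxy)dauc-8-ene-4,6,10-triol | O[C@@H]1CC(C)=C[C@H](O)[C@@]2(C)[C@@H](OCc3ccc4ccccc4c3)C[C@](O)(C(C)C)[C@@H]12 | intermediate
19 | (1S,2S,4S,5R,6R,8S,9R,10R)-8,9-epoxy-2-(naphthalen-2-ylmethoxy)daucane-4,6,10-triol | O[C@@H]1C[C@]2(C)O[C@@H]2[C@H](O)[C@@]2(C)[C@@H](OCc3ccc4ccccc4c3)C[C@](O)(C(C)C)[C@@H]12 | intermediate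
20 | angelic acid, (2Z)-2-methylbut-2-enoic acid | C/C=C(/C)C(=O)O | starting material
21 | (1R,2S,4S,5R,6R,8S,9R,10R)-8,9-epoxy-4-hydroxy-2-(naphthalen-2-ylmethoxy)daucane-6,10-diyl bis[(2Z)-2-methylbut-2-enoate] | C/C=C(/C)C(=O)O[C@@H]1C[C@]2(C)O[C@@H]2[C@H](OC(=O)/C(C)=C\C)[C@@]2(C)[C@@H](OCc3ccc4ccccc4c3)C[C@](O)(C(C)C)[C@@H]12 | intermediate
22 | (1R,2S,4S,5R,6R,8S,9R,10R)-8,9-epoxy-2,4-dihydroxydaucane-6,10-diyl bis[(2Z)-2-methylbut-2-enoate] | C/C=C(/C)C(=O)O[C@@H]1C[C@]2(C)O[C@@H]2[C@H](OC(=O)/C(C)=C\C)[C@@]2(C)[C@@H](O)C[C@](O)(C(C)C)[C@@H]12 | target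

Total step count: 13. Longest linear sequence: 12 steps (steps 1–5 and 7–13; step 6 is a one-step side branch).

**Steps most likely to fail**

Step 7 (key step). What may go wrong: poor facial selectivity in the addition of 11 to the C2 oxocarbenium ion, so that the C2 epimer dominates. The fallback sets out from 9 and comes back at 14. The annulation is run as in step 7 and its C2-epimeric product, 2-epi-lactone F1, is taken on. DDQ in wet CH2Cl2 removes the naphthylmethyl group to give the 2α,4β-diol F2, and Dess–Martin oxidation of the secondary hydroxyl gives the β-hydroxy cyclopentanone F3. The C2 centre is then set by ketone reduction instead: hydride from the convex face of the cis-bicyclo[3.3.0] skeleton (NaBH4, CeCl3, MeOH, −78 °C) should give the cis-2β,4β-diol F4. Selective 2-naphthylmethylation of its secondary hydroxyl (2-naphthylmethyl 2,2,2-trichloroacetimidate, cat. TfOH, CH2Cl2) returns 14.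

Step 9. What may go wrong: poor facial selectivity at C6 if the magnesium chelate does not form and open-chain (Felkin-type) addition competes. The fallback sets out from 15 and comes back at 17. Stereocontrol is moved from the substrate to the reagent by Brown allylboration with (+)-B-(2-methylallyl)diisopinocampheylborane (from (+)-B-methoxydiisopinocampheylborane and 16, Et2O, −78 °C; NaOH/H2O2 work-up). This reagent should attack the Re face of the C6 aldehyde in equilibrium with the lactol and give 17 directly, with no new isolated compound.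

Step 12. What may go wrong: isomerisation of the angelate to the tiglate geometry during the slow acylation of two hindered secondary hydroxyls, or incomplete acylation at the neopentyl-type 10-OH. The fallback sets out from 19 and comes back at 21. The Z-alkenes are built on the substrate instead of being carried in with the acid. Both secondary hydroxyls are esterified with the small, geometrically inert 2-[bis(2,2,2-trifluoroethoxy)phosphoryl]propanoic acid (DCC, cat. DMAP, CH2Cl2, 0 °C → rt) to give the bis(phosphonopropanoate) F5. A double Still–Gennari olefination (KN(SiMe3)2 with one extra equivalent for the tertiary hydroxyl, 18-crown-6, THF, −78 °C; acetaldehyde) should then convert both phosphonate esters into (2Z)-2-methylbut-2-enoates and return 21.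

Further compounds
F1 | step 7 | C2 epimer of 14 (2α-naphthylmethoxy; (3S,3aR,4R,6S,6aS) in the furanone numbering) | O=C1O[C@@H](C=C)[C@@]2(C)[C@H](OCc3ccc4ccccc4c3)C[C@](O)(C(C)C)[C@@H]12
F2 | step 7 | 2α,4β-diol obtained from F1 by loss of the naphthylmethyl group | O=C1O[C@@H](C=C)[C@@]2(C)[C@H](O)C[C@](O)(C(C)C)[C@@H]12
F3 | step 7 | C2 ketone (4β-hydroxy-2-oxo lactone) | O=C1O[C@@H](C=C)[C@@]2(C)C(=O)C[C@](O)(C(C)C)[C@@H]12
F4 | step 7 | cis-2β,4β-diol (14 without the naphthylmethyl group) | O=C1O[C@@H](C=C)[C@@]2(C)[C@@H](O)C[C@](O)(C(C)C)[C@@H]12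
F0 | step 9 | none | none
F5 | step 12 | 6,10-bis{2-[bis(2,2,2-trifluoroethoxy)phosphoryl]propanoate} of 19 (mixture at the two phosphonate α-carbons) | CC(C(=O)O[C@@H]1C[C@]2(C)O[C@@H]2[C@H](OC(=O)C(C)P(=O)(OCC(F)(F)F)OCC(F)(F)F)[C@@]2(C)[C@@H](OCc3ccc4ccccc4c3)C[C@](O)(C(C)C)[C@@H]12)P(=O)(OCC(F)(F)F)OCC(F)(F)F
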